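## Retrosynthetic overview

1. The target comes from fluoride global deprotection of a fully protected tetracycle; its C7 ester is installed by Pd-catalysed carbonylation of the C5=C6 enol triflate of a ring B ketone, and C5/C6 are set by reduction and equilibration.
2. The ring B ketone comes from one operation that closes rings B and D together: a Nazarov electrocyclisation (C9–C10) interrupted by intramolecular allylsilane capture (C8–C15).
3. The cross-conjugated dienone comes from a Pd-catalysed three-component carbonylative Stille coupling (CO becomes C6) of a ring A enol triflate and a ring C vinylstannane.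
4. Ring A: (S)-epichlorohydrin → cobalt-catalysed epoxide carbonylation → two Fráter–Seebach reactions (C4) → ring-closing metathesis. Ring C: hydroquinone → quinone monoketal → Rh-catalysed asymmetric alkenyl addition (C13) → trans reduction (C12).
5. Ring order: A and C separately, then B and D in one step.

Assumption and conventions: the open aldehyde–diacid drawn is taken as the target (lactol tautomers may coexist); gibberellin numbering is used (ring A C1–C5/C10, ring B C5/C6/C8/C9/C10, ring C C8/C9/C11–C14, ring D C8/C13–C16, C17 exocyclic CH2, C18 the 4-methyl, C19 the 4-carboxyl, C7 the 6-carboxyl, C20 on C10; α is the face of C19/C20, β the face of the 3-hydroxyl), the SMILES in the compound list is definitive, and TBS = tert-butyldimethylsilyl, TIPS = triisopropylsilyl, TMSE = 2-(trimethylsilyl)ethyl, NAP = naphthalen-2-ylmethyl.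

## Route

### Ring A fragment

Step 1
Reactants: 1 (S)-epichlorohydrin
Product: 3 (2S)-2-(prop-2-en-1-yl)oxirane, via (2S)-1-chloropent-4-en-2-ol 2 (not isolated)
Conditions: CH2=CHMgBr, CuI (10 mol%), THF, −40 °C; then NaOH, Et2O/H2O, rt
Reagents that add atoms: vinylmagnesium bromide C=C[Mg]Br
Why: Copper-catalysed Grignard opening of the epoxide at its CH2 terminus and Williamson-type closure of the chlorohydrin onto the chloromethyl carbon leave the chiral-pool stereocentre (later C3) untouched.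

Step 2
Reactants: 3 (2S)-2-(prop-2-en-1-yl)oxirane
Product: 4 TMSE (3S)-3-hydroxyhex-5-enoate
Conditions: Co2(CO)8 (5 mol%), 3-hydroxypyridine (10 mol%), CO (40 atm), Me3SiCH2CH2OH, THF, 60 °C
Reagents that add atoms: carbon monoxide [C-]#[O+]; 2-(trimethylsilyl)ethanol C[Si](C)(C)CCO
Why: Cobalt-catalysed alkoxycarbonylative epoxide opening (tetracarbonylcobaltate attacks the unhindered CH2, CO inserts, the alcohol releases the ester) gives the β-hydroxy ester with retention at the carbinol.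

Step 3
Reactants: 4 TMSE (3S)-3-hydroxyhex-5-enoate
Product: 6 TMSE (2S,3S)-3-hydroxy-2-methylhex-5-enoate, via dilithium dianion 5 (not isolated)
Conditions: LiN(i-Pr)2 (2.2 equiv), THF, −78 → −20 °C; MeI, DMPU, −78 → −40 °C; AcOH quench
Reagents that add atoms: iodomethane CI
Why: Fráter–Seebach alkylation of the chelated dianion places the methyl anti to the allyl group of the carbinol carbon (this centre is re-enolised in step 6).

Step 4
Reactants: 7 2-methylidenepropane-1,3-diol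
Product: 8 2-[(naphthalen-2-ylmethoxy)methyl]prop-2-en-1-ol
Conditions: NaH (1.0 equiv), 2-(bromomethyl)naphthalene, THF/DMF, 0 °C → rt (diol in excess)
Reagents that add atoms: 2-(bromomethyl)naphthalene BrCc1ccc2ccccc2c1
Why: Statistical Williamson mono-etherification of the symmetric diol.

Step 5
Reactants: 8 2-[(naphthalen-2-ylmethoxy)methyl]prop-2-en-1-ol
Product: 9 2-[(naphthalen-2-ylmethoxy)methyl]prop-2-enal
Conditions: MnO2, CH2Cl2, rt
Reagents that add atoms: none
Why: Allylic alcohol oxidation with MnO2 stops cleanly at the enal.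

Step 6
Reactants: 6 TMSE (2S,3S)-3-hydroxy-2-methylhex-5-enoate; 9 2-[(naphthalen-2-ylmethoxy)methyl]prop-2-enal
Product: 11 TMSE (2R,3S)-3-hydroxy-2-{1-hydroxy-2-[(naphthalen-2-ylmethoxy)methyl]prop-2-en-1-yl}-2-methylhex-5-enoate (both epimers at the new carbinol), via dilithium dianion 10 (not isolated)
Conditions: LiN(i-Pr)2 (2.2 equiv), THF, −78 → −10 °C; then 9, −78 °C; AcOH quench at −78 °C
Reagents that add atoms: none
Why: Fráter–Seebach aldol addition: the chelated dianion adds 1,2 to the enal on the face anti to the allyl group, so the quaternary C4 forms with methyl cis and ester trans to the C3 oxygen; the new carbinol is oxidised in step 8.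

Step 7
Reactants: 11 aldol diol
Product: 12 TMSE (1R,6S)-2,6-dihydroxy-1-methyl-3-[(naphthalen-2-ylmethoxy)methyl]cyclohex-3-ene-1-carboxylate (both C2 epimers)
Conditions: second-generation Grubbs catalyst RuCl2(H2IMes)(PCy3)(=CHPh) (5 mol%), CH2Cl2, 40 °C
Reagents that add atoms: none
Why: Ring-closing metathesis of the terminal vinyl group and the 1,1-disubstituted alkene closes ring A as the trisubstituted cyclohexene without touching the stereocentres.

Step 8
Reactants: 12 cyclohexene diol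
Product: 13 TMSE (1R,6S)-6-hydroxy-1-methyl-3-[(naphthalen-2-ylmethoxy)methyl]-2-oxocyclohex-3-ene-1-carboxylate
Conditions: MnO2 (excess), CH2Cl2, rt
Reagents that add atoms: none
Why: MnO2 oxidises only the allylic alcohol, so both carbinol epimers converge on one enone while the C3 alcohol survives under neutral conditions.

Step 9
Reactants: 13 hydroxy enone
Product: 14 TMSE (1R,6S)-6-(TBS-oxy)-1-methyl-3-[(naphthalen-2-ylmethoxy)methyl]-2-oxocyclohex-3-ene-1-carboxylate
Conditions: t-BuMe2SiOSO2CF3, 2,6-lutidine, CH2Cl2, −78 °C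
Reagents that add atoms: tert-butyldimethylsilyl triflate CC(C)(C)[Si](C)(C)OS(=O)(=O)C(F)(F)F
Why: Silyl triflate with a hindered weak base silylates the hindered secondary alcohol faster than the retro-aldol pathway can open.

Step 10
Reactants: 14 silylated enone
Product: 16 TMSE (1R,6S)-6-(TBS-oxy)-1-methyl-3-[(naphthalen-2-ylmethoxy)methyl]-2-(trifluoromethanesulfonyloxy)cyclohex-2-ene-1-carboxylate (ring A fragment), via lithium enolate 15 (not isolated)
Conditions: LiBH(s-Bu)3, THF, −78 °C; then Comins' reagent, −78 → 0 °C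
Reagents that add atoms: Comins' reagent Clc1ccc(nc1)N(S(=O)(=O)C(F)(F)F)S(=O)(=O)C(F)(F)F
Why: Conjugate hydride reduction of the enone gives the regiodefined tetrasubstituted enolate (the other α-carbon is quaternary), which is O-triflated.

### Ring C fragment

Step 11
Reactants: 17 hydroquinone
Product: 18 4-methoxyphenol
Conditions: MeI (0.4 equiv), K2CO3, acetone, reflux (excess hydroquinone recovered)
Reagents that add atoms: iodomethane CI
Why: Statistical Williamson mono-methylation of the symmetric diphenol.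

Step 12
Reactants: 18 4-methoxyphenol
Product: 19 4,4-dimethoxycyclohexa-2,5-dien-1-one
Conditions: PhI(OAc)2, MeOH, 0 °C
Reagents that add atoms: methanol CO
Why: Hypervalent-iodine oxidative dearomatisation of the para-alkoxyphenol in methanol gives the quinone monoketal.

Step 13
Reactants: 20 (2-bromoprop-2-en-1-yl)trimethylsilane
Product: 22 4,4,5,5-tetramethyl-2-[3-(trimethylsilyl)prop-1-en-2-yl]-1,3,2-dioxaborolane, via vinyllithium 21 (not isolated)
Conditions: t-BuLi (2.0 equiv), Et2O, −78 °C; then 2-isopropoxy-4,4,5,5-tetramethyl-1,3,2-dioxaborolane, −78 °C → rt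
Reagents that add atoms: 2-isopropoxy-4,4,5,5-tetramethyl-1,3,2-dioxaborolane CC(C)OB1OC(C)(C)C(C)(C)O1
Why: Bromine–lithium exchange and borylation of the vinyllithium give the alkenylboronate with the allylsilane intact.

Step 14
Reactants: 19 4,4-dimethoxycyclohexa-2,5-dien-1-one; 22 alkenylboronate (1.05 equiv)
Product: 23 (5R)-4,4-dimethoxy-5-[3-(trimethylsilyl)prop-1-en-2-yl]cyclohex-2-en-1-one
Conditions: [Rh(cod)Cl]2 (2.5 mol%), (R)-BINAP (6 mol%), KOH (0.5 equiv), 1,4-dioxane/H2O (10:1), 40 °C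
Reagents that add atoms: none
Why: Hayashi–Miyaura rhodium-catalysed asymmetric 1,4-addition desymmetrises the dienone, the BINAP–alkenylrhodium species selecting one enantiotopic enone face to set C13 (ligand antipode chosen by analogy with additions to 2-cyclohexenone).

Step 15
Reactants: 23 enone ketal
Product: 25 (5R)-4,4-dimethoxy-5-[3-(trimethylsilyl)prop-1-en-2-yl]cyclohex-1-en-1-yl trifluoromethanesulfonate, via lithium enolate 24 (not isolated)
Conditions: LiBH(s-Bu)3, THF, −78 °C; then Comins' reagent, −78 → 0 °C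
Reagents that add atoms: Comins' reagent Clc1ccc(nc1)N(S(=O)(=O)C(F)(F)F)S(=O)(=O)C(F)(F)F
Why: Conjugate reduction of the remaining enone gives the enolate on the C9 side only, and its O-triflation fixes the C8=C9 position.

Step 16
Reactants: 25 enol triflate ketal
Product: 26 (5R)-4-oxo-5-[3-(trimethylsilyl)prop-1-en-2-yl]cyclohex-1-en-1-yl trifluoromethanesulfonate
Conditions: pyridinium p-toluenesulfonate (20 mol%), acetone/H2O (10:1), rt, short contact
Reagents that add atoms: water O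
Why: Mild acetal hydrolysis frees the C12 ketone under weakly acidic conditions chosen to spare the allylsilane, the enol triflate and the enolisable C13 centre.

Step 17
Reactants: 26 ketone
Product: 27 (4S,5R)-4-hydroxy-5-[3-(trimethylsilyl)prop-1-en-2-yl]cyclohex-1-en-1-yl trifluoromethanesulfonate
Conditions: NaBH4, CeCl3·7H2O, MeOH, −78 °C
Reagents that add atoms: none
Why: Luche-type hydride reduction by axial attack on the flattened ring gives the equatorial alcohol trans to the neighbouring alkenyl substituent, setting C12 (minor cis isomer removed by chromatography).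

Step 18
Reactants: 27 trans alcohol
Product: 28 (4S,5R)-4-(TIPS-oxy)-5-[3-(trimethylsilyl)prop-1-en-2-yl]cyclohex-1-en-1-yl trifluoromethanesulfonate
Conditions: i-Pr3SiOSO2CF3, 2,6-lutidine, CH2Cl2, 0 °C
Reagents that add atoms: triisopropylsilyl triflate CC(C)[Si](OS(=O)(=O)C(F)(F)F)(C(C)C)C(C)C
Why: Silylation gives a Lewis-acid-stable ether for the cyclisation step.

Step 19
Reactants: 28 enol triflate
Product: 29 trimethyl{(4S,5R)-4-(TIPS-oxy)-5-[3-(trimethylsilyl)prop-1-en-2-yl]cyclohex-1-en-1-yl}stannane (ring C fragment)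
Conditions: Pd(PPh3)4 (5 mol%), Me3SnSnMe3, LiCl, THF, 65 °C
Reagents that add atoms: hexamethylditin C[Sn](C)(C)[Sn](C)(C)C
Why: Palladium-catalysed stannylation of the enol triflate (oxidative addition, Sn–Sn transmetallation, reductive elimination) keeps the alkene position.

### Fragment union and endgame

Step 20
Reactants: 16 ring A enol triflate; 29 ring C vinylstannane
Product: 30 TMSE (1S,6S)-6-(TBS-oxy)-1-methyl-3-[(naphthalen-2-ylmethoxy)methyl]-2-{[(4S,5R)-4-(TIPS-oxy)-5-[3-(trimethylsilyl)prop-1-en-2-yl]cyclohex-1-en-1-yl]carbonyl}cyclohex-2-ene-1-carboxylate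
Conditions: Pd(PPh3)4 (10 mol%), LiCl (3 equiv), CO (3 atm), THF, 60 °C
Reagents that add atoms: carbon monoxide [C-]#[O+]
Why: Carbonylative Stille coupling (oxidative addition of the enol triflate, CO insertion to the acylpalladium, transmetallation, reductive elimination) forms the C5–C6 and C6–C8 bonds in one catalytic step and creates no stereocentre.

Step 21
Reactants: 30 cross-conjugated dienone
Product: 33 TMSE 3β-(TBS-oxy)-12α-(TIPS-oxy)-20-(naphthalen-2-ylmethoxy)-6-oxo-7-norgibberell-16-en-19-oate (C5 epimers), via oxyallyl cation–BF3 adduct 31 (not isolated), via difluoroboron enolate 32 (not isolated)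
Conditions: BF3·OEt2 (2 equiv), CH2Cl2, −78 → −30 °C; then H2O
Reagents that add atoms: none
Why: Proposed new method: BF3 activation of the dienone triggers a conrotatory 4π Nazarov electrocyclisation that forges C9–C10 (the ring carbons C1 and C11 are the outside groups and end up trans, so H9 is anti to C20, and bonding at C10 occurs anti to the pseudo-axial C19 ester), and the oxyallyl cation is then captured at C8 by the 1,3-diaxially placed allylsilane on C13 from the face anti to C10 (SE2′ attack with loss of the silyl group as Me3SiF), closing ring D with its exocyclic methylene and both quaternary centres in one operation; the closest known reactions are interrupted Nazarov cyclisations in which allylsilanes or tethered alkenes trap the oxyallyl cation and the methylenecyclopentane annulation of 2-(silylmethyl)allyl units, but capture that builds a bridged bicyclo[3.2.1]octane across the new ring has not been shown.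

Step 22
Reactants: 33 ring B ketone
Product: 35 TMSE 3β-(TBS-oxy)-12α-(TIPS-oxy)-20-(naphthalen-2-ylmethoxy)-6-(trifluoromethanesulfonyloxy)-7-norgibberella-5,16-dien-19-oate, via potassium enolate 34 (not isolated)
Conditions: KN(SiMe3)2 (1.5 equiv), THF, −78 → −20 °C; then Comins' reagent, −78 → 0 °C
Reagents that add atoms: Comins' reagent Clc1ccc(nc1)N(S(=O)(=O)C(F)(F)F)S(=O)(=O)C(F)(F)F
Why: C5 is the only enolisable position of the ketone (C8 is quaternary), so enolate O-triflation gives the C5=C6 enol triflate from both C5 epimers.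

Step 23
Reactants: 35 enol triflate
Product: 36 bis-TMSE 3β-(TBS-oxy)-12α-(TIPS-oxy)-20-(naphthalen-2-ylmethoxy)gibberella-5,16-diene-7,19-dioate
Conditions: Pd(OAc)2 (10 mol%), dppp (12 mol%), CO (1 atm), Me3SiCH2CH2OH, Et3N, DMF, 65 °C
Reagents that add atoms: carbon monoxide [C-]#[O+]; 2-(trimethylsilyl)ethanol C[Si](C)(C)CCO
Why: Palladium-catalysed alkoxycarbonylation of the enol triflate (oxidative addition, CO insertion, alcoholysis) installs C7 as a fluoride-labile ester.

Step 24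
Reactants: 36 C5=C6 enoate
Product: 38 bis-TMSE 3β-(TBS-oxy)-12α-(TIPS-oxy)-20-(naphthalen-2-ylmethoxy)gibberell-16-ene-7,19-dioate (5β-H 6β-ester), via 6-epi diester 37 (not isolated)
Conditions: SmI2 (6 equiv), HMPA, t-BuOH, THF, −78 → 0 °C; then t-BuOK (0.5 equiv), t-BuOH/THF, rt
Reagents that add atoms: none
Why: Single-electron conjugate reduction protonates C5 from the β face, anti to the axial C19 ester and C20 group (as in reductions of steroidal 14-enes), giving the trans A/B fusion, and enolate equilibration then moves the C6 ester to the more stable position trans to C4.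

Step 25
Reactants: 38 saturated diester
Product: 40 bis-TMSE 3β-(TBS-oxy)-12α-(TIPS-oxy)-20-oxogibberell-16-ene-7,19-dioate, via C20 alcohol 39 (not isolated)
Conditions: DDQ, CH2Cl2/pH 7 buffer, 0 °C; then Dess–Martin periodinane, NaHCO3, CH2Cl2, 0 °C
Reagents that add atoms: none
Why: Oxidative cleavage of the naphthylmethyl ether and immediate Dess–Martin oxidation of the neopentyl alcohol (telescoped to outrun 19,20-lactonisation) give the C20 aldehyde.

Step 26
Reactants: 40 protected aldehyde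
Product: 41 3β,12α-dihydroxy-20-oxogibberell-16-ene-7,19-dioic acid (target)
Conditions: Bu4NF (12 equiv), THF, 0 → 45 °C; then dilute aq HCl to pH 3
Reagents that add atoms: none
Why: Fluoride removes both silyl ethers and fragments both TMSE esters (β-elimination of ethylene) without hydroxide, so retro-aldol epimerisation at C3 is avoided.

## Compound list

1 | (S)-epichlorohydrin, (2S)-2-(chloromethyl)oxirane | ClC[C@@H]1CO1 | starting material
2 | (2S)-1-chloropent-4-en-2-ol | C=CC[C@H](O)CCl | intermediate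
3 | (2S)-2-(prop-2-en-1-yl)oxirane | C=CC[C@H]1CO1 | intermediate
4 | TMSE (3S)-3-hydroxyhex-5-enoate | C=CC[C@H](O)CC(=O)OCC[Si](C)(C)C | intermediate
5 | dilithium alkoxide–enolate of 4 | C=CC[C@H](O[Li])C=C(O[Li])OCC[Si](C)(C)C | intermediate
6 | TMSE (2S,3S)-3-hydroxy-2-methylhex-5-enoate | C=CC[C@H](O)[C@H](C)C(=O)OCC[Si](C)(C)C | intermediate
7 | 2-methylidenepropane-1,3-diol | C=C(CO)CO | starting material
8 | 2-[(naphthalen-2-ylmethoxy)methyl]prop-2-en-1-ol | C=C(CO)COCc1ccc2ccccc2c1 | intermediate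
9 | 2-[(naphthalen-2-ylmethoxy)methyl]prop-2-enal | C=C(C=O)COCc1ccc2ccccc2c1 | intermediate
10 | dilithium alkoxide–enolate of 6 | C=CC[C@H](O[Li])C(C)=C(O[Li])OCC[Si](C)(C)C | intermediate
11 | TMSE (2R,3S)-3-hydroxy-2-{1-hydroxy-2-[(naphthalen-2-ylmethoxy)methyl]prop-2-en-1-yl}-2-methylhex-5-enoate (epimers at the side-chain carbinol) | C=CC[C@H](O)[C@@](C)(C(=O)OCC[Si](C)(C)C)C(O)C(=C)COCc1ccc2ccccc2c1 | intermediate
12 | TMSE (1R,6S)-2,6-dihydroxy-1-methyl-3-[(naphthalen-2-ylmethoxy)methyl]cyclohex-3-ene-1-carboxylate (C2 epimers) | C1(COCc2ccc3ccccc3c2)=CC[C@H](O)[C@@](C)(C(=O)OCC[Si](C)(C)C)C1O | intermediate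
13 | TMSE (1R,6S)-6-hydroxy-1-methyl-3-[(naphthalen-2-ylmethoxy)methyl]-2-oxocyclohex-3-ene-1-carboxylate | C1(COCc2ccc3ccccc3c2)=CC[C@H](O)[C@@](C)(C(=O)OCC[Si](C)(C)C)C1=O | intermediate
14 | TMSE (1R,6S)-6-(TBS-oxy)-1-methyl-3-[(naphthalen-2-ylmethoxy)methyl]-2-oxocyclohex-3-ene-1-carboxylate | C1(COCc2ccc3ccccc3c2)=CC[C@H](O[Si](C)(C)C(C)(C)C)[C@@](C)(C(=O)OCC[Si](C)(C)C)C1=O | intermediate
15 | lithium enolate from conjugate reduction of 14 | C1(COCc2ccc3ccccc3c2)CC[C@H](O[Si](C)(C)C(C)(C)C)[C@@](C)(C(=O)OCC[Si](C)(C)C)C=1O[Li] | intermediate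
16 | TMSE (1R,6S)-6-(TBS-oxy)-1-methyl-3-[(naphthalen-2-ylmethoxy)methyl]-2-(trifluoromethanesulfonyloxy)cyclohex-2-ene-1-carboxylate (ring A fragment) | C1(COCc2ccc3ccccc3c2)CC[C@H](O[Si](C)(C)C(C)(C)C)[C@@](C)(C(=O)OCC[Si](C)(C)C)C=1OS(=O)(=O)C(F)(F)F | intermediate
17 | hydroquinone | Oc1ccc(O)cc1 | starting material
18 | 4-methoxyphenol | COc1ccc(O)cc1 | intermediate
19 | 4,4-dimethoxycyclohexa-2,5-dien-1-one | COC1(OC)C=CC(=O)C=C1 | intermediate
20 | (2-bromoprop-2-en-1-yl)trimethylsilane | C=C(Br)C[Si](C)(C)C | starting material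
21 | [3-(trimethylsilyl)prop-1-en-2-yl]lithium | C=C([Li])C[Si](C)(C)C | intermediate
22 | 4,4,5,5-tetramethyl-2-[3-(trimethylsilyl)prop-1-en-2-yl]-1,3,2-dioxaborolane | C=C(C[Si](C)(C)C)B1OC(C)(C)C(C)(C)O1 | intermediate
23 | (5R)-4,4-dimethoxy-5-[3-(trimethylsilyl)prop-1-en-2-yl]cyclohex-2-en-1-one | O=C1C=CC(OC)(OC)[C@@H](C(=C)C[Si](C)(C)C)C1 | intermediate
24 | lithium enolate from conjugate reduction of 23 | [Li]OC1=CCC(OC)(OC)[C@@H](C(=C)C[Si](C)(C)C)C1 | intermediate
25 | (5R)-4,4-dimethoxy-5-[3-(trimethylsilyl)prop-1-en-2-yl]cyclohex-1-en-1-yl trifluoromethanesulfonate | FC(F)(F)S(=O)(=O)OC1=CCC(OC)(OC)[C@@H](C(=C)C[Si](C)(C)C)C1 | intermediate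
26 | (5R)-4-oxo-5-[3-(trimethylsilyl)prop-1-en-2-yl]cyclohex-1-en-1-yl trifluoromethanesulfonate | FC(F)(F)S(=O)(=O)OC1=CCC(=O)[C@@H](C(=C)C[Si](C)(C)C)C1 | intermediate
27 | (4S,5R)-4-hydroxy-5-[3-(trimethylsilyl)prop-1-en-2-yl]cyclohex-1-en-1-yl trifluoromethanesulfonate | FC(F)(F)S(=O)(=O)OC1=CC[C@H](O)[C@@H](C(=C)C[Si](C)(C)C)C1 | intermediate
28 | (4S,5R)-4-(TIPS-oxy)-5-[3-(trimethylsilyl)prop-1-en-2-yl]cyclohex-1-en-1-yl trifluoromethanesulfonate | FC(F)(F)S(=O)(=O)OC1=CC[C@H](O[Si](C(C)C)(C(C)C)C(C)C)[C@@H](C(=C)C[Si](C)(C)C)C1 | intermediate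
29 | trimethyl{(4S,5R)-4-(TIPS-oxy)-5-[3-(trimethylsilyl)prop-1-en-2-yl]cyclohex-1-en-1-yl}stannane (ring C fragment) | C[Sn](C)(C)C1=CC[C@H](O[Si](C(C)C)(C(C)C)C(C)C)[C@@H](C(=C)C[Si](C)(C)C)C1 | intermediate
30 | cross-conjugated dienone: TMSE (1S,6S)-6-(TBS-oxy)-1-methyl-3-[(naphthalen-2-ylmethoxy)methyl]-2-{[(4S,5R)-4-(TIPS-oxy)-5-[3-(trimethylsilyl)prop-1-en-2-yl]cyclohex-1-en-1-yl]carbonyl}cyclohex-2-ene-1-carboxylate | C1(COCc2ccc3ccccc3c2)CC[C@H](O[Si](C)(C)C(C)(C)C)[C@@](C)(C(=O)OCC[Si](C)(C)C)C=1C(=O)C1=CC[C@H](O[Si](C(C)C)(C(C)C)C(C)C)[C@@H](C(=C)C[Si](C)(C)C)C1 | intermediate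
31 | BF3-bound oxyallyl cation after C9–C10 closure (rings A, B and C; cation at C8, allylsilane on C13) | [C+]23C[C@H](C(=C)C[Si](C)(C)C)[C@@H](O[Si](C(C)C)(C(C)C)C(C)C)C[C@H]2[C@]1(COCc4ccc5ccccc5c4)CC[C@H](O[Si](C)(C)C(C)(C)C)[C@@](C)(C(=O)OCC[Si](C)(C)C)C1=C3O[B-](F)(F)F | intermediate
32 | tetracyclic difluoroboron C5=C6 enolate | C=C1C[C@]23C[C@H]1[C@@H](O[Si](C(C)C)(C(C)C)C(C)C)C[C@H]2[C@]1(COCc4ccc5ccccc5c4)CC[C@H](O[Si](C)(C)C(C)(C)C)[C@@](C)(C(=O)OCC[Si](C)(C)C)C1=C3OB(F)F | intermediate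
33 | TMSE 3β-(TBS-oxy)-12α-(TIPS-oxy)-20-(naphthalen-2-ylmethoxy)-6-oxo-7-norgibberell-16-en-19-oate (C5 epimers) | C=C1C[C@]23C[C@H]1[C@@H](O[Si](C(C)C)(C(C)C)C(C)C)C[C@H]2[C@]1(COCc4ccc5ccccc5c4)CC[C@H](O[Si](C)(C)C(C)(C)C)[C@@](C)(C(=O)OCC[Si](C)(C)C)C1C3=O | intermediate
34 | potassium C5=C6 enolate of 33 | C=C1C[C@]23C[C@H]1[C@@H](O[Si](C(C)C)(C(C)C)C(C)C)C[C@H]2[C@]1(COCc4ccc5ccccc5c4)CC[C@H](O[Si](C)(C)C(C)(C)C)[C@@](C)(C(=O)OCC[Si](C)(C)C)C1=C3O[K] | intermediate
35 | C5=C6 enol triflate of 33 | C=C1C[C@]23C[C@H]1[C@@H](O[Si](C(C)C)(C(C)C)C(C)C)C[C@H]2[C@]1(COCc4ccc5ccccc5c4)CC[C@H](O[Si](C)(C)C(C)(C)C)[C@@](C)(C(=O)OCC[Si](C)(C)C)C1=C3OS(=O)(=O)C(F)(F)F | intermediate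
36 | bis-TMSE 3β-(TBS-oxy)-12α-(TIPS-oxy)-20-(naphthalen-2-ylmethoxy)gibberella-5,16-diene-7,19-dioate | C=C1C[C@]23C[C@H]1[C@@H](O[Si](C(C)C)(C(C)C)C(C)C)C[C@H]2[C@]1(COCc4ccc5ccccc5c4)CC[C@H](O[Si](C)(C)C(C)(C)C)[C@@](C)(C(=O)OCC[Si](C)(C)C)C1=C3C(=O)OCC[Si](C)(C)C | intermediate
37 | 6-epimer of 38 (5β-H, 6α-ester) | C=C1C[C@]23C[C@H]1[C@@H](O[Si](C(C)C)(C(C)C)C(C)C)C[C@H]2[C@]1(COCc4ccc5ccccc5c4)CC[C@H](O[Si](C)(C)C(C)(C)C)[C@@](C)(C(=O)OCC[Si](C)(C)C)[C@H]1[C@H]3C(=O)OCC[Si](C)(C)C | intermediate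
38 | bis-TMSE 3β-(TBS-oxy)-12α-(TIPS-oxy)-20-(naphthalen-2-ylmethoxy)gibberell-16-ene-7,19-dioate (5β-H, 6β-ester) | C=C1C[C@]23C[C@H]1[C@@H](O[Si](C(C)C)(C(C)C)C(C)C)C[C@H]2[C@]1(COCc4ccc5ccccc5c4)CC[C@H](O[Si](C)(C)C(C)(C)C)[C@@](C)(C(=O)OCC[Si](C)(C)C)[C@H]1[C@@H]3C(=O)OCC[Si](C)(C)C | intermediate
39 | bis-TMSE 3β-(TBS-oxy)-12α-(TIPS-oxy)-20-hydroxygibberell-16-ene-7,19-dioate | C=C1C[C@]23C[C@H]1[C@@H](O[Si](C(C)C)(C(C)C)C(C)C)C[C@H]2[C@]1(CO)CC[C@H](O[Si](C)(C)C(C)(C)C)[C@@](C)(C(=O)OCC[Si](C)(C)C)[C@H]1[C@@H]3C(=O)OCC[Si](C)(C)C | intermediate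
40 | bis-TMSE 3β-(TBS-oxy)-12α-(TIPS-oxy)-20-oxogibberell-16-ene-7,19-dioate | C=C1C[C@]23C[C@H]1[C@@H](O[Si](C(C)C)(C(C)C)C(C)C)C[C@H]2[C@]1(C=O)CC[C@H](O[Si](C)(C)C(C)(C)C)[C@@](C)(C(=O)OCC[Si](C)(C)C)[C@H]1[C@@H]3C(=O)OCC[Si](C)(C)C | intermediate
41 | 3β,12α-dihydroxy-20-oxogibberell-16-ene-7,19-dioic acid (CNP0218328.1) | C=C1C[C@]23C[C@H]1[C@@H](O)C[C@H]2[C@]1(C=O)CC[C@H](O)[C@@](C)(C(=O)O)[C@H]1[C@@H]3C(=O)O | target

## Step count and risks

Total step count: 26. Longest linear sequence: 15 steps (steps 1, 2, 3, 6, 7, 8, 9, 10 and 20–26; the ring C line, steps 11, 12, 14–19 and 20–26, is equally long), which is 58% of the total.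

Steps most likely to fail:

**Step 21 (the proposed Nazarov–allylsilane cascade).** The allylsilane may attack the C9 terminus before electrocyclisation (giving a bicyclo[2.2.2]octane), may be protodesilylated, or the conrotation may take the wrong sense relative to the ring A stereocentres. The fallback uses only known reactions, sets out from 30 and comes back at 33. Buffered mCPBA (CH2Cl2, −20 °C) epoxidises only the electron-rich allylsilane alkene of 30 to the epoxysilane F1. AcOH in aqueous THF opens it with loss of the silyl group to the transposed allylic alcohol F2, and Ac2O/pyridine gives the allylic acetate F3. A conventional Nazarov cyclisation with proton loss (BF3·OEt2, CH2Cl2, 0 °C) gives the ring-fused cyclopentenone F4 (C8=C9, C10 quaternary). SmI2/HMPA/MeOH conjugate reduction delivers hydrogen to C9 anti to C20 and gives the ketone F5. KN(SiMe3)2 followed by Pd(PPh3)4 then closes ring D by intramolecular Tsuji–Trost allylation of the C8 enolate, giving 33.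

**Step 20 (carbonylative Stille coupling of a tetrasubstituted enol triflate flanked by a quaternary carbon).** Slow oxidative addition or direct, CO-free coupling could intervene. The fallback replaces the three-component coupling by a formylation, 1,2-addition and oxidation sequence; it sets out from 16 and 29 and comes back at 30. Palladium-catalysed formylation of 16 (Pd(PPh3)4, CO, Bu3SnH, THF, 50 °C) gives the enal F6. Tin–lithium exchange of 29 (MeLi, THF, −78 °C) gives the vinyllithium F7, which adds to F6 to give the bis-allylic alcohol F8. Dess–Martin oxidation of F8 gives 30.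

**Step 22 (enol triflate from a ketone whose only α-hydrogen sits between two quaternary carbons).** Deprotonation at C5 may be too slow. The fallback avoids enolate chemistry; it sets out from 33 and comes back at 36, skipping 35. Condensation with hydrazine (N2H4·H2O, Et3N, EtOH, 80 °C) gives the hydrazone F9. Barton iodination (I2, tetramethylguanidine, THF, 0 °C) gives the vinyl iodide F10, which is alkoxycarbonylated under the conditions of step 23 to give 36.

## Further compounds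

F1 | step 21 | epoxysilane of 30 (oxirane on the former allylsilane alkene) | C1(COCc2ccc3ccccc3c2)CC[C@H](O[Si](C)(C)C(C)(C)C)[C@@](C)(C(=O)OCC[Si](C)(C)C)C=1C(=O)C1=CC[C@H](O[Si](C(C)C)(C(C)C)C(C)C)[C@@H](C2(C[Si](C)(C)C)CO2)C1
F2 | step 21 | dienone with a 3-hydroxyprop-1-en-2-yl group on C13 | C1(COCc2ccc3ccccc3c2)CC[C@H](O[Si](C)(C)C(C)(C)C)[C@@](C)(C(=O)OCC[Si](C)(C)C)C=1C(=O)C1=CC[C@H](O[Si](C(C)C)(C(C)C)C(C)C)[C@@H](C(=C)CO)C1
F3 | step 21 | dienone with a 3-acetoxyprop-1-en-2-yl group on C13 | C1(COCc2ccc3ccccc3c2)CC[C@H](O[Si](C)(C)C(C)(C)C)[C@@](C)(C(=O)OCC[Si](C)(C)C)C=1C(=O)C1=CC[C@H](O[Si](C(C)C)(C(C)C)C(C)C)[C@@H](C(=C)COC(C)=O)C1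
F4 | step 21 | tricyclic C8=C9 cyclopentenone bearing the allylic acetate (C5 epimers) | C23C[C@H](C(=C)COC(C)=O)[C@@H](O[Si](C(C)C)(C(C)C)C(C)C)CC=2[C@]1(COCc4ccc5ccccc5c4)CC[C@H](O[Si](C)(C)C(C)(C)C)[C@@](C)(C(=O)OCC[Si](C)(C)C)C1C3=O
F5 | step 21 | tricyclic saturated C6 ketone bearing the allylic acetate (9β-H; C5 and C8 epimers) | C23C[C@H](C(=C)COC(C)=O)[C@@H](O[Si](C(C)C)(C(C)C)C(C)C)C[C@H]2[C@]1(COCc4ccc5ccccc5c4)CC[C@H](O[Si](C)(C)C(C)(C)C)[C@@](C)(C(=O)OCC[Si](C)(C)C)C1C3=O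
F6 | step 20 | TMSE (1S,6S)-6-(TBS-oxy)-2-formyl-1-methyl-3-[(naphthalen-2-ylmethoxy)methyl]cyclohex-2-ene-1-carboxylate | C1(COCc2ccc3ccccc3c2)CC[C@H](O[Si](C)(C)C(C)(C)C)[C@@](C)(C(=O)OCC[Si](C)(C)C)C=1C=O
F7 | step 20 | {(4S,5R)-4-(TIPS-oxy)-5-[3-(trimethylsilyl)prop-1-en-2-yl]cyclohex-1-en-1-yl}lithium | [Li]C1=CC[C@H](O[Si](C(C)C)(C(C)C)C(C)C)[C@@H](C(=C)C[Si](C)(C)C)C1
F8 | step 20 | bis-allylic alcohol corresponding to 30 (carbinol epimers) | C1(COCc2ccc3ccccc3c2)CC[C@H](O[Si](C)(C)C(C)(C)C)[C@@](C)(C(=O)OCC[Si](C)(C)C)C=1C(O)C1=CC[C@H](O[Si](C(C)C)(C(C)C)C(C)C)[C@@H](C(=C)C[Si](C)(C)C)C1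
F9 | step 22 | C6 hydrazone of 33 | C=C1C[C@]23C[C@H]1[C@@H](O[Si](C(C)C)(C(C)C)C(C)C)C[C@H]2[C@]1(COCc4ccc5ccccc5c4)CC[C@H](O[Si](C)(C)C(C)(C)C)[C@@](C)(C(=O)OCC[Si](C)(C)C)C1C3=NN
F10 | step 22 | C5=C6 vinyl iodide (6-iodo analogue of 35) | C=C1C[C@]23C[C@H]1[C@@H](O[Si](C(C)C)(C(C)C)C(C)C)C[C@H]2[C@]1(COCc4ccc5ccccc5c4)CC[C@H](O[Si](C)(C)C(C)(C)C)[C@@](C)(C(=O)OCC[Si](C)(C)C)C1=C3I
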